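**Retrosynthetic overview**
1. Target 16 ⇐ tetraol 15: ring B is closed last, by capture of the C7' quinone methide by the C9 hydroxyl.
2. 15 ⇐ spiroketal lactone 14: LiAlH4 releases the tertiary C8–OH and the C9 alcohol and removes the chiral ketal.
3. 14 ⇐ sinapyl alcohol 3 + 8-oxygenated monolignol surrogate 11: one-pot oxidative 8–8' cross-coupling, bis-quinone methide 12, ring A closed by capture of the C7 quinone methide by the C9' hydroxyl.
4. 11 ⇐ syringaldehyde 4 (azlactone, hydrolysis to the arylpyruvic acid enol 7, ketal with menthone 8); 3 ⇐ sinapic acid 1.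
5. Ring order: ring A (C7–O–C9') in step 6, ring B (C7'–O–C9) in step 8.

Assumption: lignan numbering is used (C7/C8/C9 for the half carrying the tertiary OH, primed atoms for the sinapyl alcohol half). The face selectivity in step 6 is expected from a steric model of the ketal (attack anti to the isopropyl-bearing side), not from experiment; the enantiomer of menthone in step 5 is chosen so that (8R)-14 is formed.

**Route**

Step 1
Reactants: 1 sinapic acid, (E)-3-(4-hydroxy-3,5-dimethoxyphenyl)prop-2-enoic acid
Product: 2 methyl sinapate, methyl (E)-3-(4-hydroxy-3,5-dimethoxyphenyl)prop-2-enoate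
Conditions: MeOH, H2SO4 (cat.), reflux
Reagents that add atoms: methanol, CO
Why: Fischer esterification; the phenol and the E-alkene are untouched and no stereocentre is formed.

Step 2
Reactants: 2 methyl sinapate
Product: 3 sinapyl alcohol, (E)-4-(3-hydroxyprop-1-enyl)-2,6-dimethoxyphenol
Conditions: iBu2AlH (4.5 equiv), toluene, 0 °C; EtOH then H2O
Reagents that add atoms: none
Why: 1,2-reduction of a cinnamate ester by iBu2AlH is the standard monolignol preparation; the aluminium phenoxide shields the phenol and the E geometry is kept.

Step 3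
Reactants: 4 syringaldehyde (4-hydroxy-3,5-dimethoxybenzaldehyde), 5 N-acetylglycine
Product: 6 (Z)-4-(4-acetoxy-3,5-dimethoxybenzylidene)-2-methyl-1,3-oxazol-5(4H)-one
Conditions: Ac2O, NaOAc, 100 °C
Reagents that add atoms: acetic anhydride, CC(=O)OC(C)=O
Why: Erlenmeyer–Plöchl azlactone synthesis; Ac2O cyclodehydrates 5, the oxazolone condenses with the aldehyde to the thermodynamic Z-alkene, and the phenol is acetylated on the way.

Step 4
Reactants: 6 azlactone
Product: 7 3-(4-hydroxy-3,5-dimethoxyphenyl)pyruvic acid, written as its Z-enol (Z)-2-hydroxy-3-(4-hydroxy-3,5-dimethoxyphenyl)prop-2-enoic acid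
Conditions: 3 M HCl, reflux
Reagents that add atoms: water, O
Why: Acid hydrolysis of the azlactone, the enamide and the aryl acetate is the classical route to arylpyruvic acids, which crystallise as the Z-enol.

Step 5
Reactants: 7 arylpyruvic acid enol, 8 menthone, trans-2-isopropyl-5-methylcyclohexanone, of the handedness required for 14
Product: 11 3-[(Z)-4-hydroxy-3,5-dimethoxybenzylidene]-6-isopropyl-9-methyl-1,4-dioxaspiro[4.5]decan-2-one (menthone ketal of 7 with the enol-ether oxygen axial), via tris-silyl derivative 9 (not isolated), via silyl ether ketal 10 (not isolated)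
Conditions: N,O-bis(trimethylsilyl)acetamide (3.3 equiv), CH2Cl2, rt; then 8, Me3SiOTf (5 mol %), −40 °C; aq. citric acid; SiO2 separation of the spiro epimers
Reagents that add atoms: none
Why: Noyori-type ketalisation to a 1,3-dioxolan-4-one: Me3SiOTf activates menthone toward the silyl enol ether and silyl ester oxygens of 9 with loss of (Me3Si)2O, and the low temperature prevents epimerisation of menthone next to the carbonyl. The spiro carbon forms as both epimers; the epimer with the enol-ether oxygen axial is isolated and the other is re-equilibrated with Me3SiOTf.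

Step 6
Reactants: 3 sinapyl alcohol, 11 spiroketal phenol (1.5 equiv)
Product: 14 ring-A tetrahydrofuran spiroketal lactone: 2-aryl-4-[aryl(hydroxy)methyl]tetrahydrofuran whose C3 is C3 of the menthone-ketal dioxolanone (7R,8R,8'R; both C7' epimers; aryl = 4-hydroxy-3,5-dimethoxyphenyl), via bis-quinone methide 12 (not isolated), via quinone methide 13 (not isolated)
Conditions: Ag2O (1.1 equiv), CH2Cl2–acetone, 0 °C, 3 added over 4 h; filter; THF–H2O, AcOH (cat.), rt
Reagents that add atoms: water, O
Why: Proposed new method: Ag2O takes one electron from each phenol; the radical of 11 has its spin at C8 as a hindered captodative 1,3-dioxolan-4-on-5-yl radical that does not dimerise, so the transient sinapyl radical captures it (persistent-radical effect) in an 8–8' bond formed anti to the isopropyl-flanked face of the ketal (dioxolanonyl radicals and enolates react anti to the acetal substituent), which sets C8; bis-quinone methide 12 then closes ring A as in the biosynthesis by 5-exo capture of the C7 quinone methide by the C9' hydroxyl (sets C7, aryl exo), the C7' quinone methide 13 is hydrated to both epimers (reset in step 8), and of the two C8' epimers only the one shown can later close ring B, the other being removed after step 8; the closest known reactions are the oxidative 8–8' dehydrodimerisation of sinapyl alcohol to syringaresinol and its cross-coupling with sinapate esters.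

Step 7
Reactants: 14 spiroketal lactone
Product: 15 (2R,3S,4R)-2-(4-hydroxy-3,5-dimethoxyphenyl)-3-hydroxy-3-(hydroxymethyl)-4-[hydroxy(4-hydroxy-3,5-dimethoxyphenyl)methyl]tetrahydrofuran (7R,8S,8'R; both C7' epimers)
Conditions: LiAlH4 (6 equiv), THF, 0 °C to rt; H2O, aq. NaOH
Reagents that add atoms: none
Why: Hydride reduction of a 1,3-dioxolan-4-one (known for Seebach-type dioxolanones): attack at the lactone carbonyl opens the ring, the hemiketal alkoxide collapses to menthone (reduced on to menthol) and the tertiary C8 alkoxide, and the aldehyde is reduced to the C9 alcohol; no stereocentre is touched.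

Step 8
Reactants: 15 tetraol
Product: 16 8-hydroxysyringaresinol (7R,8S,7'S,8'R)
Conditions: camphorsulfonic acid (5 mol %), CH2Cl2–THF, 0 °C, 30 min; aq. NaHCO3
Reagents that add atoms: none
Why: Acid converts the p-hydroxybenzylic C7' alcohol into its quinone methide, which is captured 5-exo by the C9 hydroxyl (the only hydroxyl that can reach C7' through a five-membered ring, and only with cis fusion) from the convex side, so the aryl group ends up exo (sets C7' as S under kinetic control, as in the biosynthetic ring closure). C8 and C8' are not involved; any C7 or C7' epimer is separated and re-equilibrated under the same conditions.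

**Compound list**
1 | sinapic acid | COc1cc(/C=C/C(=O)O)cc(OC)c1O | starting material
2 | methyl sinapate | COC(=O)/C=C/c1cc(OC)c(O)c(OC)c1 | intermediate
3 | sinapyl alcohol | COc1cc(/C=C/CO)cc(OC)c1O | intermediate
4 | syringaldehyde | COc1cc(C=O)cc(OC)c1O | starting material
5 | N-acetylglycine | CC(=O)NCC(=O)O | starting material
6 | (Z)-4-(4-acetoxy-3,5-dimethoxybenzylidene)-2-methyl-1,3-oxazol-5(4H)-one | CC(=O)Oc1c(OC)cc(/C=C2\N=C(C)OC2=O)cc1OC | intermediate
7 | 3-(4-hydroxy-3,5-dimethoxyphenyl)pyruvic acid, Z-enol | COc1cc(/C=C(\O)C(=O)O)cc(OC)c1O | intermediate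
8 | menthone (one enantiomer; configuration of menthone and its ketal carbon not encoded in the SMILES of 8, 10–14 and F2) | CC(C)C1CCC(C)CC1=O | starting material
9 | tris(trimethylsilyl) derivative of 7 (silyl enol ether, silyl ester, aryl silyl ether) | COc1cc(/C=C(\O[Si](C)(C)C)C(=O)O[Si](C)(C)C)cc(OC)c1O[Si](C)(C)C | intermediate (not isolated)
10 | aryl trimethylsilyl ether of 11 | COc1cc(/C=C2\OC3(OC2=O)CC(C)CCC3C(C)C)cc(OC)c1O[Si](C)(C)C | intermediate (not isolated)
11 | 3-[(Z)-4-hydroxy-3,5-dimethoxybenzylidene]-6-isopropyl-9-methyl-1,4-dioxaspiro[4.5]decan-2-one (menthone ketal, enol-ether oxygen axial) | COc1cc(/C=C2\OC3(OC2=O)CC(C)CCC3C(C)C)cc(OC)c1O | intermediate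
12 | 8–8' bis-quinone methide (C8 in the dioxolanone, C8' bearing CH2OH) | COC1=CC(=C[C@@H](CO)[C@]2(C=C3C=C(OC)C(=O)C(OC)=C3)OC4(OC2=O)CC(C)CCC4C(C)C)C=C(OC)C1=O | intermediate (not isolated)
13 | C7' quinone methide with ring A closed | COC1=CC(=C[C@H]2CO[C@H](c3cc(OC)c(O)c(OC)c3)[C@]24OC5(OC4=O)CC(C)CCC5C(C)C)C=C(OC)C1=O | intermediate (not isolated)
14 | ring-A tetrahydrofuran spiroketal lactone (7R,8R,8'R; C7' both epimers, left open in the SMILES) | COc1cc(C(O)[C@H]2CO[C@H](c3cc(OC)c(O)c(OC)c3)[C@]24OC5(OC4=O)CC(C)CCC5C(C)C)cc(OC)c1O | intermediate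
15 | tetraol (7R,8S,8'R; C7' both epimers, left open in the SMILES) | COc1cc(C(O)[C@H]2CO[C@H](c3cc(OC)c(O)c(OC)c3)[C@@]2(O)CO)cc(OC)c1O | intermediate
16 | 8-hydroxysyringaresinol | COc1cc([C@H]2OC[C@]3(O)[C@@H](c4cc(OC)c(O)c(OC)c4)OC[C@H]23)cc(OC)c1O | target

**Step count and risks**

Total step count: 8. Longest linear sequence: 6 (steps 3 to 8, from syringaldehyde).

The three steps most likely to fail:

Step 6 (cross-coupling). The risks are homodimerisation of 3 to syringaresinol, O–C coupling, and an unproven face bias. The fallback oxidises only the ketal partner and uses the second unit as a closed-shell nucleophile. It sets out from 3 and 11. Compound 3 is peracetylated (Ac2O, pyridine) to sinapyl alcohol diacetate F1, which cannot form a phenoxyl radical. Compound 11, made from the menthone enantiomer that gives the drawn C8 configuration in this coupling, is oxidised with PhI(OAc)2 in (CF3)2CHOH–CH2Cl2 at −20 °C to its phenoxonium ion, whose charge at C8 is stabilised by the ketal oxygen. The styrene carbon C8' of F1 attacks C8 anti to the isopropyl side, and the C7' cation and the C7 quinone methide are hydrated on work-up to the diol diacetate F2 (C7 and C7' epimer mixture). LiAlH4 removes the ketal, reduces the lactone carbonyl and cleaves both acetates to give the pentaol F3. Under the conditions of step 8 both benzylic alcohols ionise and are captured by the C9' and C9 hydroxyls, which brings the route back at 16.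

Step 5 (chiral ketal). The risks are sluggish ketalisation of a hindered ketone, a spiro epimer mixture, and only moderate shielding by the isopropyl group. The fallback takes the controlling centre from a stereodefined α-hydroxy acid instead, and sets out from 7. D-Lactate dehydrogenase (NADH recycled by formate dehydrogenase and HCO2Na) reduces 7 to (R)-3-(4-hydroxy-3,5-dimethoxyphenyl)lactic acid F4. Pivalaldehyde (TsOH cat., pentane, water separator) gives the cis acetal (2R,5R)-2-tert-butyl-5-(4-hydroxy-3,5-dimethoxybenzyl)-1,3-dioxolan-4-one F5. DDQ in dioxane dehydrogenates it through the p-quinone methide to (R)-2-tert-butyl-5-[(Z)-4-hydroxy-3,5-dimethoxybenzylidene]-1,3-dioxolan-4-one F6, which has no spiro isomerism and whose tert-butyl group blocks one face. F6 replaces 11 under the conditions of step 6 to give the tert-butyl acetal analogue of 14, F7, and LiAlH4 brings the route back at 15.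

Step 8 (ring B closure). The risks are C7/C7' epimer mixtures and quinone methide side reactions under acid. The fallback closes ring B at the lactone level under base, and sets out from 14. K2CO3 in MeOH opens the dioxolanone by methanolysis and releases menthone; the C7' hydroxyl lactonises, and the p-hydroxybenzylic lactone equilibrates through its phenoxide quinone methide to the exo-aryl hydroxy lactone F8 (the 9-oxo analogue of 16). iBu2AlH at −78 °C gives the lactol F9. Et3SiH with CF3CO2H at −40 °C removes the lactol hydroxyl through the oxocarbenium ion, which brings the route back at 16.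

**Further compounds**
F1 | step 6 | sinapyl alcohol diacetate | CC(=O)OC/C=C/c1cc(OC)c(OC(C)=O)c(OC)c1
F2 | step 6 | 8–8' coupled diol diacetate with the menthone-ketal dioxolanone at C8 (C7 and C7' both epimers) | CC(=O)OC[C@H](C(O)c1cc(OC)c(OC(C)=O)c(OC)c1)[C@]2(C(O)c3cc(OC)c(O)c(OC)c3)OC4(OC2=O)CC(C)CCC4C(C)C
F3 | step 6 | pentaol (8S,8'R)-1,4-bis(4-hydroxy-3,5-dimethoxyphenyl)-2,3-bis(hydroxymethyl)butane-1,2,4-triol (C7 and C7' both epimers) | COc1cc(C(O)[C@@H](CO)[C@](O)(CO)C(O)c2cc(OC)c(O)c(OC)c2)cc(OC)c1O
F4 | step 5 | (R)-3-(4-hydroxy-3,5-dimethoxyphenyl)lactic acid | COc1cc(C[C@@H](O)C(=O)O)cc(OC)c1O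
F5 | step 5 | (2R,5R)-2-tert-butyl-5-(4-hydroxy-3,5-dimethoxybenzyl)-1,3-dioxolan-4-one | COc1cc(C[C@H]2O[C@@H](C(C)(C)C)OC2=O)cc(OC)c1O
F6 | step 5 | (R)-2-tert-butyl-5-[(Z)-4-hydroxy-3,5-dimethoxybenzylidene]-1,3-dioxolan-4-one | COc1cc(/C=C2\O[C@@H](C(C)(C)C)OC2=O)cc(OC)c1O
F7 | step 5 | tert-butyl acetal analogue of 14 (C7' both epimers) | COc1cc(C(O)[C@H]2CO[C@H](c3cc(OC)c(O)c(OC)c3)[C@]24O[C@@H](C(C)(C)C)OC4=O)cc(OC)c1O
F8 | step 8 | 8-hydroxy-9-oxosyringaresinol (hydroxy lactone) | COc1cc([C@H]2OC(=O)[C@]3(O)[C@@H](c4cc(OC)c(O)c(OC)c4)OC[C@H]23)cc(OC)c1O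
F9 | step 8 | lactol of F8 (C9 both epimers) | COc1cc([C@H]2OC(O)[C@]3(O)[C@@H](c4cc(OC)c(O)c(OC)c4)OC[C@H]23)cc(OC)c1O
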